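**Strategy.** The route treats C8(OH)–C8'–C7'(O) as a tertiary aldol unit that is carried through the synthesis as a 4,5-dihydroisoxazole. The feature exploited is that C9 (ring A) and C9' (ring B) lie on the same face of the fusion bond C8–C8'. This is the geometry of a ring-bound Z-alkene, so C8=C8' is held in a dihydrodioxepine ketal. In one operation an aryl nitrile oxide, guided by the magnesium alkoxide of the C7 carbinol, forms C8–O and C8'–C7' on one face. C8 and C8' are thereby set from C7. The precursor is the (7R)-allylic alcohol 7, made from an iodo-dioxepine and O-benzylvanillin. N–O cleavage, Felkin-controlled reduction at C7' and ring closure at C9 and C9' follow.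

Key step: step 6

Remark: lignan numbering is used for all intermediates. Compound 6 is the commercial benzyl ether of vanillin. The CIP descriptor of C8' changes with its neighbours (S in 12–15, R in 16–21) while its geometry stays the same.

**Step 1**
Reactants: 1 but-2-yne-1,4-diol
Product: 3 (E)-2-iodobut-2-ene-1,4-diol (both CH2OH groups cis), via vinylstannane 2 (not isolated)
Conditions: Bu3SnH (1.05 equiv, slow addition), PdCl2(PPh3)2 (1 mol %), THF, 0 °C to rt; then iodine (1.05 equiv), 0 °C; aq Na2S2O3
Reagents that add atoms: iodine, [I][I]; tributyltin hydride, CCCC[SnH](CCCC)CCCC (its tin stays only in 2)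
Why: Palladium-catalysed hydrostannation adds H and Sn to the same face of the symmetrical alkyne, so the two CH2OH groups end cis as the ring of 5 demands (anti hydroalumination with Red-Al or LiAlH4 would place them trans and the seven-membered ketal could not close), and iododestannylation then replaces tin with retention of geometry.

**Step 2**
Reactants: 3 (E)-2-iodobut-2-ene-1,4-diol; 4 2,2-dimethoxypropane
Product: 5 5-iodo-2,2-dimethyl-4,7-dihydro-1,3-dioxepine
Conditions: 4 (3 equiv), pyridinium p-toluenesulfonate (5 mol %), CH2Cl2, 4 Å molecular sieves, reflux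
Reagents that add atoms: 2,2-dimethoxypropane (4), COC(C)(C)OC
Why: Acid-catalysed transketalisation is the established way from cis-but-2-ene-1,4-diols to 4,7-dihydro-1,3-dioxepines, it is driven by uptake of methanol on the sieves, and the vinyl iodide is inert to it.

**Step 3**
Reactants: 5 5-iodo-2,2-dimethyl-4,7-dihydro-1,3-dioxepine; 6 4-(benzyloxy)-3-methoxybenzaldehyde
Product: 7 (R)-[4-(benzyloxy)-3-methoxyphenyl](2,2-dimethyl-4,7-dihydro-1,3-dioxepin-5-yl)methanol
Conditions: CrCl2 (10 mol %), N-[2-(4-isopropyl-4,5-dihydro-1,3-oxazol-2-yl)-6-methylphenyl]methanesulfonamide (11 mol %, the enantiomer that gives (R)-7), 1,8-bis(dimethylamino)naphthalene (11 mol %), NiCl2·(2,9-dimethyl-1,10-phenanthroline) (2 mol %), Mn powder (2 equiv), Cp2ZrCl2 (1.1 equiv), LiCl (2 equiv), MeCN, rt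
Reagents that add atoms: none
Why: In this catalytic asymmetric Nozaki–Hiyama–Kishi reaction nickel activates the carbon–iodine bond, the alkenyl group passes to ligand-bound chromium and adds to the Si face of the aldehyde to set C7 as R, without the strong base or the allylic alkoxide elimination an alkenyllithium could bring, and the sense of induction is to be confirmed on 7 by Mosher ester analysis since both ligand enantiomers are available from valinol.

**Step 4**
Reactants: 6 4-(benzyloxy)-3-methoxybenzaldehyde
Product: 8 (E)-4-(benzyloxy)-3-methoxybenzaldehyde oxime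
Conditions: NH2OH·HCl (1.2 equiv), NaOAc (1.3 equiv), EtOH–H2O, rt
Reagents that add atoms: hydroxylamine hydrochloride, Cl.NO
Why: This is an acetate-buffered condensation of an aromatic aldehyde with hydroxylamine (oxime formation), which touches neither ether.

**Step 5**
Reactants: 8 (E)-4-(benzyloxy)-3-methoxybenzaldehyde oxime
Product: 9 4-(benzyloxy)-N-hydroxy-3-methoxybenzimidoyl chloride
Conditions: N-chlorosuccinimide (1.0 equiv), DMF, 0 °C to rt
Reagents that add atoms: N-chlorosuccinimide, O=C1CCC(=O)N1Cl
Why: Chlorination of the aldoxime carbon with N-chlorosuccinimide in DMF is the standard entry to hydroximoyl chlorides, and with one equivalent at or below room temperature it should outrun chlorination of the dialkoxyarene ring.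

**Step 6 (key step)**
Reactants: 7 (R)-allylic alcohol; 9 4-(benzyloxy)-N-hydroxy-3-methoxybenzimidoyl chloride
Product: 12 (7R,8S,8'S)-isoxazoline cis-fused to the dioxepane, via magnesium alkoxide 10 (not isolated), via nitrile oxide 11 (not isolated)
Conditions: 7, i-PrOH (3.3 equiv), EtMgBr (3.0 equiv), CH2Cl2, 0 °C; then 9 (1.5 equiv) in CH2Cl2 by syringe pump, 0 °C to rt, 24–48 h; aqueous work-up
Reagents that add atoms: ethylmagnesium bromide, CC[Mg]Br (its MgBr stays only in 10)
Why: Isopropoxymagnesium bromide dehydrochlorinates 9 to nitrile oxide 11, whose oxygen binds to the magnesium of alkoxide 10, so the concerted suprafacial (3+2) cycloaddition runs inside a complex and should outpace both the unassisted addition to a trisubstituted alkene and the dimerisation of 11. The closest known reaction type is the magnesium-alkoxide-directed nitrile oxide cycloaddition to secondary allylic alcohols. The one new ring, the dihydroisoxazole O–C8–C8'–C7'=N, is closed by intermolecular cycloaddition with C8–O and C8'–C7' formed together on one alkene face, and it ends cis-fused to the seven-membered ring. C8 is controlled by C7: in the reactive conformer O7–Mg lies outside next to the dipole oxygen, H7 lies inside over the alkene and the aryl group points away from the dipole, which turns (7R) into (8S) with O7 and O8 syn. C8' follows from C8 because the addition is syn and C9 and C9' are locked cis by the ketal. The regioselectivity needed (oxygen to C8) is secured twice, by the short magnesium bridge that reaches only C8 and by the usual preference of the nitrile oxide oxygen for the more substituted alkene carbon.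

**Step 7**
Reactants: 12 isoxazoline
Product: 14 (7R,8S,8'S)-β-hydroxy ketone (dioxepane with 8-OH and the C7' aroyl group cis), via hydroxy imine 13 (not isolated)
Conditions: Raney Ni, H2 (1 atm), B(OH)3 (5 equiv), MeOH–H2O (5:1), rt
Reagents that add atoms: water, O
Why: Hydrogenolysis of the weak N–O bond gives imine 13, which the boric acid buffer hydrolyses before further reduction (reductive opening of an isoxazoline to a β-hydroxy ketone), no bond at C7, C8 or C8' is touched, and the near-neutral medium at room temperature avoids retro-aldol cleavage, epimerisation at C8' and loss of the ketal or benzyl ethers.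

**Step 8**
Reactants: 14 β-hydroxy ketone
Product: 15 7,8-bis(trimethylsilyl) ether of 14
Conditions: N-(trimethylsilyl)imidazole (5 equiv), CH2Cl2, rt to 35 °C
Reagents that add atoms: N-(trimethylsilyl)imidazole, C[Si](C)(C)n1ccnc1
Why: This strong but non-acidic and non-enolising silyl donor caps O7 and the hindered tertiary O8, which shuts off retro-aldol cleavage, lactol formation from O7 and any chelate or internal hydride delivery through O8, the latter being expected to give the 1,3-anti diol and hence the wrong C7' epimer because the bulky C7 arm would sit equatorial in the cyclic transition state.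

**Step 9**
Reactants: 15 bis-silyl ether ketone
Product: 16 (7R,8S,7'S,8'R)-7'-alcohol
Conditions: i-Bu2AlH (2.5 equiv), CH2Cl2, −78 °C; Rochelle salt work-up
Reagents that add atoms: none
Why: This is a Felkin–Anh-controlled hydride addition to an α-branched aryl ketone, in which H8' lies next to the aryl ring, the fully substituted C8 screens one carbonyl face and hydride enters from the C9' side (a metal contact to the C9' oxygen would direct the same way), giving (7'S), which is the 1,3-syn relation of O8 and O7' and later places the aryl group cis to H8' in ring A.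

**Step 10**
Reactants: 16 7'-alcohol
Product: 17 (1R,2S,3R,4S)-1,4-bis[4-(benzyloxy)-3-methoxyphenyl]-2,3-bis(hydroxymethyl)butane-1,2,4-triol
Conditions: AcOH–THF–H2O (3:1:1), rt
Reagents that add atoms: none
Why: Aqueous acetic acid hydrolyses the labile seven-membered isopropylidene ketal and both trimethylsilyl ethers (ketal and silyl ether hydrolysis with all C–O bonds of the substrate kept) but is too weak to ionise the two alkoxybenzylic carbinols, so C7 and C7' keep their configuration.

**Step 11**
Reactants: 17 pentaol
Product: 20 4,4'-di-O-benzyl-8-hydroxypinoresinol, via bis-mesylate 18 (not isolated), via ring B mesylate 19 (not isolated)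
Conditions: MsCl (2.1 equiv), pyridine, −20 °C, 2 h; then rt to 50 °C
Reagents that add atoms: methanesulfonyl chloride, CS(=O)(=O)Cl (its atoms stay only in 18 and 19)
Why: Fast selective sulfonylation of the two primary hydroxyls is followed by two 5-exo-tet Williamson-type etherifications, the classical closure of lignan polyols to furofurans, in which O7 displaces the C9' mesylate (ring B) and O7' the C9 mesylate (ring A), the three- and four-membered alternatives are slower without strong base, and all four stereocentres are carried over because substitution occurs only at C9 and C9'.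

**Step 12**
Reactants: 20 4,4'-di-O-benzyl-8-hydroxypinoresinol
Product: 21 8-hydroxypinoresinol (7R,8S,7'S,8'R)
Conditions: H2 (1 atm), 10% Pd/C, EtOAc, rt, stopped when 20 is consumed
Reagents that add atoms: none
Why: Hydrogenolysis of aryl benzyl ethers over Pd/C is much faster than that of the ring benzylic ethers C7–O and C7'–O in a neutral solvent at one atmosphere, so stopping at full conversion should free both phenols without opening the furofuran.

**Compound list**

| No. | Name | SMILES | Role |
|---|---|---|---|
| 1 | but-2-yne-1,4-diol | OCC#CCO | starting material |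
| 2 | (E)-2-(tributylstannyl)but-2-ene-1,4-diol | OC/C([Sn](CCCC)(CCCC)CCCC)=C\CO | intermediate |
| 3 | (E)-2-iodobut-2-ene-1,4-diol | OC/C(I)=C\CO | intermediate |
| 4 | 2,2-dimethoxypropane | COC(C)(C)OC | starting material |
| 5 | 5-iodo-2,2-dimethyl-4,7-dihydro-1,3-dioxepine | CC1(C)OCC=C(I)CO1 | intermediate |
| 6 | 4-(benzyloxy)-3-methoxybenzaldehyde | COc1cc(C=O)ccc1OCc1ccccc1 | starting material |
| 7 | (R)-[4-(benzyloxy)-3-methoxyphenyl](2,2-dimethyl-4,7-dihydro-1,3-dioxepin-5-yl)methanol | CC1(C)OCC=C(CO1)[C@H](O)c1ccc(OCc2ccccc2)c(OC)c1 | intermediate |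
| 8 | (E)-4-(benzyloxy)-3-methoxybenzaldehyde oxime | COc1cc(/C=N/O)ccc1OCc1ccccc1 | intermediate |
| 9 | 4-(benzyloxy)-N-hydroxy-3-methoxybenzimidoyl chloride | COc1cc(C(Cl)=NO)ccc1OCc1ccccc1 | intermediate |
| 10 | bromomagnesium alkoxide of 7 | CC1(C)OCC=C(CO1)[C@H](O[Mg]Br)c1ccc(OCc2ccccc2)c(OC)c1 | intermediate |
| 11 | 4-(benzyloxy)-3-methoxybenzonitrile oxide | COc1cc(C#[N+][O-])ccc1OCc1ccccc1 | intermediate |
| 12 | (7R,8S,8'S)-3-aryl-4,5-dihydroisoxazole cis-fused at C4 (C8', H) and C5 (C8) to the 2,2-dimethyl-1,3-dioxepane, C5 bearing the (R)-aryl(hydroxy)methyl group | COc1cc(C2=NO[C@]3([C@H](O)c4ccc(OCc5ccccc5)c(OC)c4)COC(C)(C)OC[C@H]23)ccc1OCc1ccccc1 | intermediate |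
| 13 | β-hydroxy ketimine from N–O cleavage of 12 | COc1cc(C(=N)[C@H]2COC(C)(C)OC[C@]2(O)[C@H](O)c3ccc(OCc4ccccc4)c(OC)c3)ccc1OCc1ccccc1 | intermediate |
| 14 | (7R,8S,8'S)-β-hydroxy ketone, 8-OH and aroyl cis on the dioxepane | COc1cc(C(=O)[C@H]2COC(C)(C)OC[C@]2(O)[C@H](O)c3ccc(OCc4ccccc4)c(OC)c3)ccc1OCc1ccccc1 | intermediate |
| 15 | 7,8-bis(trimethylsilyl) ether of 14 | COc1cc(C(=O)[C@H]2COC(C)(C)OC[C@]2(O[Si](C)(C)C)[C@H](O[Si](C)(C)C)c3ccc(OCc4ccccc4)c(OC)c3)ccc1OCc1ccccc1 | intermediate |
| 16 | (7R,8S,7'S,8'R)-7'-alcohol from 15 | COc1cc([C@@H](O)[C@H]2COC(C)(C)OC[C@]2(O[Si](C)(C)C)[C@H](O[Si](C)(C)C)c3ccc(OCc4ccccc4)c(OC)c3)ccc1OCc1ccccc1 | intermediate |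
| 17 | (1R,2S,3R,4S)-1,4-bis[4-(benzyloxy)-3-methoxyphenyl]-2,3-bis(hydroxymethyl)butane-1,2,4-triol | COc1cc([C@@H](O)[C@@H](CO)[C@](O)(CO)[C@H](O)c2ccc(OCc3ccccc3)c(OC)c2)ccc1OCc1ccccc1 | intermediate |
| 18 | 9,9'-bis(methanesulfonate) of 17 | COc1cc([C@@H](O)[C@@H](COS(C)(=O)=O)[C@](O)(COS(C)(=O)=O)[C@H](O)c2ccc(OCc3ccccc3)c(OC)c2)ccc1OCc1ccccc1 | intermediate |
| 19 | ring B tetrahydrofuran with 8-OH, C9 mesylate and free C7' carbinol | COc1cc([C@@H](O)[C@H]2CO[C@H](c3ccc(OCc4ccccc4)c(OC)c3)[C@@]2(O)COS(C)(=O)=O)ccc1OCc1ccccc1 | intermediate |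
| 20 | 4,4'-di-O-benzyl-8-hydroxypinoresinol | COc1cc([C@H]2OC[C@]3(O)[C@@H](c4ccc(OCc5ccccc5)c(OC)c4)OC[C@H]23)ccc1OCc1ccccc1 | intermediate |
| 21 | 8-hydroxypinoresinol (7R,8S,7'S,8'R) | COc1cc([C@H]2OC[C@]3(O)[C@@H](c4ccc(O)c(OC)c4)OC[C@H]23)ccc1O | target |

Total step count: 12.
Longest linear sequence: 10 (steps 1, 2, 3, 6, 7, 8, 9, 10, 11, 12).

**Steps most likely to fail**

**Step 6.** Addition to the hindered trisubstituted alkene may be sluggish, so that 11 is lost by dimerisation. Facial selectivity may also erode through a second reactive conformer of the carbinol, because C8' carries only hydrogen cis to C7 and allylic strain is weak.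

The fallback takes facial control away from C7. It sets out from 5 and 9 and returns at 12.
- Iodide 5 is lithiated (t-BuLi, Et2O, −78 °C) to 5-lithio-2,2-dimethyl-4,7-dihydro-1,3-dioxepine F1.
- F1 is trapped with paraformaldehyde as (2,2-dimethyl-4,7-dihydro-1,3-dioxepin-5-yl)methanol F2.
- This achiral primary allylic alcohol is combined with Et2Zn and diisopropyl tartrate (the enantiomer that gives the C8/C8' geometry of 12) in CHCl3–dioxane at 0 °C. It takes up the nitrile oxide released from 9 in a tartrate–zinc-mediated asymmetric cycloaddition to give the 5-(hydroxymethyl)isoxazoline F3.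
- Dess–Martin oxidation gives the isoxazoline-5-carbaldehyde F4.
- 4-(Benzyloxy)-3-methoxyphenylmagnesium bromide F5, made from the commercial aryl bromide, adds under chelation of magnesium by the aldehyde oxygen and the ring oxygen on C8. Attack comes from the side of the C9 methylene group, which should give (7R).

**Step 11.** Discrimination among five hydroxyl groups may be incomplete. Other possible failures are ether formation between O9 and C9' at a half-sulfonylated stage, slow substitution at the neopentyl-type C9, and oxirane formation from O8.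

The fallback inverts the roles of the partners and starts again from 17. A catalytic amount of camphorsulfonic acid in CH2Cl2 at 0 °C ionises the two alkoxybenzylic carbinols. O9 and O9' then capture C7' and C7 in 5-exo fashion, with each aryl group turning to the convex face. A short contact time keeps the closure under kinetic control. The fallback returns at 20 and makes no new compound (entry F0).

**Step 3.** Enantioselection in the chromium-mediated addition to an aromatic aldehyde may be incomplete, or catalyst turnover may be slow.

The fallback sets C7 by reduction instead of addition. It sets out from 5 and 6 and returns at 7.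
- A ligand-free coupling (CrCl2, 3 equiv, NiCl2, 1 mol %, DMF, rt) gives the racemic allylic alcohol F6.
- MnO2 in CH2Cl2 oxidises it to the aryl alkenyl ketone F7.
- Corey–Bakshi–Shibata reduction follows, using (S)-5,5-diphenyl-2-methyl-3,4-propano-1,3,2-oxazaborolidine (10 mol %) and BH3·SMe2 in THF at −30 °C. The α-branched alkenyl group is expected to act as the large substituent, so (R)-7 should result. The sense is again to be checked by Mosher ester analysis.

**Further compounds**
F1 | step 6 | 5-lithio-2,2-dimethyl-4,7-dihydro-1,3-dioxepine | CC1(C)OCC=C([Li])CO1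
F2 | step 6 | (2,2-dimethyl-4,7-dihydro-1,3-dioxepin-5-yl)methanol | CC1(C)OCC=C(CO)CO1
F3 | step 6 | 5-(hydroxymethyl)isoxazoline with the C8/C8' geometry of 12 | COc1cc(C2=NO[C@]3(CO)COC(C)(C)OC[C@H]23)ccc1OCc1ccccc1
F4 | step 6 | isoxazoline-5-carbaldehyde with the C8/C8' geometry of 12 | COc1cc(C2=NO[C@]3(C=O)COC(C)(C)OC[C@H]23)ccc1OCc1ccccc1
F5 | step 6 | 4-(benzyloxy)-3-methoxyphenylmagnesium bromide | COc1cc([Mg]Br)ccc1OCc1ccccc1
F0 | step 11 | none | none
F6 | step 3 | racemic [4-(benzyloxy)-3-methoxyphenyl](2,2-dimethyl-4,7-dihydro-1,3-dioxepin-5-yl)methanol | CC1(C)OCC=C(CO1)C(O)c1ccc(OCc2ccccc2)c(OC)c1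
F7 | step 3 | [4-(benzyloxy)-3-methoxyphenyl](2,2-dimethyl-4,7-dihydro-1,3-dioxepin-5-yl)methanone | CC1(C)OCC=C(CO1)C(=O)c1ccc(OCc2ccccc2)c(OC)c1
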